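## Retrosynthetic overview

1. The target comes from global MOM removal of a tris-MOM chalcone. Its aryl–C(=O) bond is cut to a C6 aryllithium (MOM-directed) and a ring B cinnamoyl Weinreb amide.
2. The pyran ring (last ring formed) comes from Markovnikov hydroalkoxylation of the isopropenyl group of an (R)-lavandulyl phenol by its one free ortho-OH.
3. The prenyl arm comes from Wittig isopropylidenation of the aldehyde released by half-reduction of a seven-membered aryl lactone.
4. Key C–C bond (benzylic CH2 to the stereogenic CH): a carbene-generated homoenolate of 4-methylpenta-2,4-dienal (β-carbon made nucleophilic) adds to the electrophilic CH2 of an ortho-quinone methide in an enantioselective [4+3] annulation. This benzoxepinone is the first ring formed and is opened again in the next step.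
5. The quinone methide precursor (a phenol sulfone) comes from 2,4,6-trihydroxybenzaldehyde; both benzene rings are bought.

The enantiomer of the aminoindanol triazolium salt that leads to the (4S) lactone is assigned by a test reaction; both mirror images are commercial.

## Route

Step 1
Reactants: 1 2,4,6-trihydroxybenzaldehyde
Product: 2 2,6-dihydroxy-4-methoxybenzaldehyde
Conditions: MeI (1.05 equiv), K2CO3 (1.0 equiv), DMF, 0 °C → rt
Reagents that add atoms: iodomethane, CI
Why: Williamson O-methylation in which only the 4-OH is free of hydrogen bonding to the formyl group and is the most acidic, so one equivalent of base and MeI alkylates it selectively.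

Step 2
Reactants: 2 2,6-dihydroxy-4-methoxybenzaldehyde
Product: 3 2-hydroxy-4-methoxy-6-(methoxymethoxy)benzaldehyde
Conditions: MOMCl (1.1 equiv), i-Pr2NEt (1.5 equiv), CH2Cl2, 0 °C → rt
Reagents that add atoms: chloromethyl methyl ether, COCCl
Why: MOM ether formation stops after one ortho-OH because the remaining OH is then locked in a strong hydrogen bond to the aldehyde and no longer reacts.

Step 3
Reactants: 3 2-hydroxy-4-methoxy-6-(methoxymethoxy)benzaldehyde
Product: 5 5-methoxy-3-(methoxymethoxy)-2-[(4-methylbenzenesulfonyl)methyl]phenol, via salicyl alcohol 4 (not isolated)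
Conditions: NaBH4 (1.0 equiv), MeOH, 0 °C; then p-TolSO2Na (3 equiv), AcOH, rt, 12 h
Reagents that add atoms: sodium 4-methylbenzenesulfinate, Cc1ccc(cc1)S(=O)[O-].[Na+]
Why: Borohydride reduction gives the electron-rich salicyl alcohol, which ionises in acetic acid to a stabilised benzylic cation that excess sulfinate captures at sulfur (S-alkylation) before it can self-condense, the MOM ether surviving the weak acid.

Step 4
Reactants: 6 methacrolein (2-methylprop-2-enal); 7 (triphenylphosphoranylidene)acetaldehyde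
Product: 8 (2E)-4-methylpenta-2,4-dienal
Conditions: 6 (3 equiv), toluene, 80 °C, sealed tube; distillation
Reagents that add atoms: none
Why: Wittig olefination with a formyl-stabilised ylide is E-selective, and the excess of volatile methacrolein suppresses a second homologation.

Step 5
Reactants: 5 5-methoxy-3-(methoxymethoxy)-2-[(4-methylbenzenesulfonyl)methyl]phenol; 8 (2E)-4-methylpenta-2,4-dienal
Product: 10 (4S)-8-methoxy-6-(methoxymethoxy)-4-(prop-1-en-2-yl)-4,5-dihydro-1-benzoxepin-2(3H)-one, via ortho-quinone methide 9 (not isolated)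
Conditions: cis-2-(2,4,6-trimethylphenyl)-5a,10b-dihydro-4H,6H-indeno[2,1-b][1,2,4]triazolo[4,3-d][1,4]oxazin-2-ium chloride (15 mol%, enantiomer as required for the (4S) lactone), Cs2CO3 (1.5 equiv), 4 Å molecular sieves, THF, 0 °C → rt, 8 (1.5 equiv) added over 4 h
Reagents that add atoms: none
Why: Carbonate expels sulfinate from the phenoxide of 5 to give quinone methide 9, while the chiral triazolylidene turns enal 8 into a Breslow-type homoenolate whose β-carbon, shielded on one face by the aminoindane backbone, adds to the exocyclic CH2 of 9 before the phenoxide closes the acyl azolium to the lactone, a carbene-catalysed homoenolate [4+3] annulation that sets the only stereocentre.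

Step 6
Reactants: 10 (4S)-8-methoxy-6-(methoxymethoxy)-4-(prop-1-en-2-yl)-4,5-dihydro-1-benzoxepin-2(3H)-one
Product: 11 (3S)-3-{[2-hydroxy-4-methoxy-6-(methoxymethoxy)phenyl]methyl}-4-methylpent-4-enal
Conditions: i-Bu2AlH (1.15 equiv), CH2Cl2, −78 °C, 1 h; aq. potassium sodium tartrate
Reagents that add atoms: none
Why: Partial reduction of the aryl lactone at −78 °C stops at the aluminium hemiacetal, which releases the phenol aldehyde (open form of the seven-membered lactol) on work-up, and the stereocentre is β to the carbonyl so it cannot epimerise.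

Step 7
Reactants: 11 (3S)-3-{[2-hydroxy-4-methoxy-6-(methoxymethoxy)phenyl]methyl}-4-methylpent-4-enal
Product: 12 5-methoxy-3-(methoxymethoxy)-2-[(2R)-5-methyl-2-(prop-1-en-2-yl)hex-4-en-1-yl]phenol
Conditions: i-PrPPh3I (3.0 equiv), n-BuLi (2.9 equiv), THF, 0 °C; add 11 at −78 °C → rt
Reagents that add atoms: isopropyltriphenylphosphonium iodide, CC(C)[P+](c1ccccc1)(c1ccccc1)c1ccccc1.[I-]
Why: Wittig olefination with the non-stabilised isopropylidene ylide (one extra equivalent is consumed by the phenol) turns the aldehyde into the prenyl arm and completes the (R)-lavandulyl chain without touching the non-acidic stereocentre.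

Step 8
Reactants: 12 5-methoxy-3-(methoxymethoxy)-2-[(2R)-5-methyl-2-(prop-1-en-2-yl)hex-4-en-1-yl]phenol
Product: 13 (3R)-7-methoxy-5-(methoxymethoxy)-2,2-dimethyl-3-(3-methylbut-2-en-1-yl)-3,4-dihydro-2H-1-benzopyran
Conditions: (R,R)-N,N'-bis(3,5-di-tert-butylsalicylidene)-1,2-cyclohexanediaminocobalt (divalent cobalt, 3 mol%), N-fluoro-2,4,6-trimethylpyridinium trifluoromethanesulfonate (1.5 equiv), PhSiH3 (1.5 equiv), PhCF3, 0 °C → rt
Reagents that add atoms: none
Why: Cobalt-hydride hydrogen-atom transfer goes faster to the unhindered 1,1-disubstituted isopropenyl group than to the trisubstituted prenyl alkene, and oxidation of the tertiary radical with capture by the only free phenol closes the gem-dimethyl pyran ring (Mukaiyama-type Markovnikov hydroalkoxylation by radical–polar crossover) under non-acidic conditions that keep the MOM ether and the adjacent stereocentre intact.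

Step 9
Reactants: 14 2,4-dihydroxybenzaldehyde
Product: 15 2,4-bis(methoxymethoxy)benzaldehyde
Conditions: MOMCl (2.5 equiv), K2CO3 (3 equiv), acetone, reflux
Reagents that add atoms: chloromethyl methyl ether, COCCl
Why: Williamson-type acetalisation under forcing carbonate conditions protects both phenols, including the hydrogen-bonded ortho one.

Step 10
Reactants: 15 2,4-bis(methoxymethoxy)benzaldehyde; 16 diethyl {2-[methoxy(methyl)amino]-2-oxoethyl}phosphonate
Product: 17 (2E)-3-[2,4-bis(methoxymethoxy)phenyl]-N-methoxy-N-methylprop-2-enamide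
Conditions: NaH (1.1 equiv), THF, 0 °C → rt
Reagents that add atoms: none
Why: Horner–Wadsworth–Emmons olefination with an amide-stabilised phosphonate anion gives the E-configured cinnamoyl Weinreb amide.

Step 11
Reactants: 13 (3R)-7-methoxy-5-(methoxymethoxy)-2,2-dimethyl-3-(3-methylbut-2-en-1-yl)-3,4-dihydro-2H-1-benzopyran; 17 (2E)-3-[2,4-bis(methoxymethoxy)phenyl]-N-methoxy-N-methylprop-2-enamide
Product: 19 (2E)-3-[2,4-bis(methoxymethoxy)phenyl]-1-[(3R)-7-methoxy-5-(methoxymethoxy)-2,2-dimethyl-3-(3-methylbut-2-en-1-yl)-3,4-dihydro-2H-1-benzopyran-6-yl]prop-2-en-1-one, via 6-lithiochroman 18 (not isolated)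
Conditions: n-BuLi (1.15 equiv), THF, 0 °C, 1 h; then 17 (1.2 equiv), −78 → 0 °C; aq. NH4Cl
Reagents that add atoms: none
Why: Directed ortho-metalation removes the C6 hydrogen that lies between the strongly coordinating OMOM group and the OMe group (C8–H has only weaker ether neighbours), and the aryllithium adds 1,2 to the Weinreb amide, whose chelated adduct collapses to the E-enone only on work-up (Weinreb ketone synthesis).

Step 12
Reactants: 19 (2E)-3-[2,4-bis(methoxymethoxy)phenyl]-1-[(3R)-7-methoxy-5-(methoxymethoxy)-2,2-dimethyl-3-(3-methylbut-2-en-1-yl)-3,4-dihydro-2H-1-benzopyran-6-yl]prop-2-en-1-one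
Product: 20 (2E)-3-(2,4-dihydroxyphenyl)-1-[(3R)-5-hydroxy-7-methoxy-2,2-dimethyl-3-(3-methylbut-2-en-1-yl)-3,4-dihydro-2H-1-benzopyran-6-yl]prop-2-en-1-one
Conditions: 3 M aq. HCl, MeOH, 40 °C, dark
Reagents that add atoms: none
Why: Acid-catalysed acetal exchange with methanol removes all three MOM groups (the one ortho to the ketone fastest), while the isolated prenyl alkene, the pyran ring and the E-enone tolerate dilute HCl at this temperature.

## Compound list

1 | 2,4,6-trihydroxybenzaldehyde | O=Cc1c(O)cc(O)cc1O | starting material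
2 | 2,6-dihydroxy-4-methoxybenzaldehyde | COc1cc(O)c(C=O)c(O)c1 | intermediate
3 | 2-hydroxy-4-methoxy-6-(methoxymethoxy)benzaldehyde | COCOc1cc(OC)cc(O)c1C=O | intermediate
4 | 2-(hydroxymethyl)-5-methoxy-3-(methoxymethoxy)phenol | COCOc1cc(OC)cc(O)c1CO | intermediate
5 | 5-methoxy-3-(methoxymethoxy)-2-[(4-methylbenzenesulfonyl)methyl]phenol | COCOc1cc(OC)cc(O)c1CS(=O)(=O)c1ccc(C)cc1 | intermediate
6 | methacrolein (2-methylprop-2-enal) | CC(=C)C=O | starting material
7 | (triphenylphosphoranylidene)acetaldehyde | O=CC=P(c1ccccc1)(c1ccccc1)c1ccccc1 | starting material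
8 | (2E)-4-methylpenta-2,4-dienal | CC(=C)/C=C/C=O | intermediate
9 | 3-methoxy-5-(methoxymethoxy)-6-methylidenecyclohexa-2,4-dien-1-one | C=C1C(=O)C=C(OC)C=C1OCOC | intermediate
10 | (4S)-8-methoxy-6-(methoxymethoxy)-4-(prop-1-en-2-yl)-4,5-dihydro-1-benzoxepin-2(3H)-one | COc1cc(OCOC)c2C[C@H](C(C)=C)CC(=O)Oc2c1 | intermediate
11 | (3S)-3-{[2-hydroxy-4-methoxy-6-(methoxymethoxy)phenyl]methyl}-4-methylpent-4-enal | COc1cc(O)c(C[C@H](C(C)=C)CC=O)c(OCOC)c1 | intermediate
12 | 5-methoxy-3-(methoxymethoxy)-2-[(2R)-5-methyl-2-(prop-1-en-2-yl)hex-4-en-1-yl]phenol | COc1cc(O)c(C[C@H](C(C)=C)CC=C(C)C)c(OCOC)c1 | intermediate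
13 | (3R)-7-methoxy-5-(methoxymethoxy)-2,2-dimethyl-3-(3-methylbut-2-en-1-yl)-3,4-dihydro-2H-1-benzopyran | COc1cc2c(c(OCOC)c1)C[C@@H](CC=C(C)C)C(C)(C)O2 | intermediate
14 | 2,4-dihydroxybenzaldehyde | O=Cc1ccc(O)cc1O | starting material
15 | 2,4-bis(methoxymethoxy)benzaldehyde | COCOc1ccc(C=O)c(OCOC)c1 | intermediate
16 | diethyl {2-[methoxy(methyl)amino]-2-oxoethyl}phosphonate | CCOP(=O)(CC(=O)N(C)OC)OCC | starting material
17 | (2E)-3-[2,4-bis(methoxymethoxy)phenyl]-N-methoxy-N-methylprop-2-enamide | COCOc1ccc(/C=C/C(=O)N(C)OC)c(OCOC)c1 | intermediate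
18 | [(3R)-7-methoxy-5-(methoxymethoxy)-2,2-dimethyl-3-(3-methylbut-2-en-1-yl)-3,4-dihydro-2H-1-benzopyran-6-yl]lithium | COc1cc2c(c(OCOC)c1[Li])C[C@@H](CC=C(C)C)C(C)(C)O2 | intermediate
19 | (2E)-3-[2,4-bis(methoxymethoxy)phenyl]-1-[(3R)-7-methoxy-5-(methoxymethoxy)-2,2-dimethyl-3-(3-methylbut-2-en-1-yl)-3,4-dihydro-2H-1-benzopyran-6-yl]prop-2-en-1-one | COc1cc2c(c(OCOC)c1C(=O)/C=C/c1ccc(OCOC)cc1OCOC)C[C@@H](CC=C(C)C)C(C)(C)O2 | intermediate
20 | (2E)-3-(2,4-dihydroxyphenyl)-1-[(3R)-5-hydroxy-7-methoxy-2,2-dimethyl-3-(3-methylbut-2-en-1-yl)-3,4-dihydro-2H-1-benzopyran-6-yl]prop-2-en-1-one | COc1cc2c(c(O)c1C(=O)/C=C/c1ccc(O)cc1O)C[C@@H](CC=C(C)C)C(C)(C)O2 | target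

## Step count and risks

Total step count: 12. Longest linear sequence: 9 steps (steps 1, 2, 3, 5, 6, 7, 8, 11, 12).

Three steps most likely to fail:

**Step 5 (carbene [4+3] annulation).** The dienal-derived Breslow intermediate may react at its δ-carbon or be protonated at the β-carbon, the donor-rich quinone methide 9 may be a sluggish electrophile, and the enantioselectivity for this enal is untested. The fallback sets out from 5 and comes back at 10. Treating 5 with vinylmagnesium bromide (3 equiv, THF, −78 → 0 °C) releases 9 and traps it as 5-methoxy-3-(methoxymethoxy)-2-(prop-2-en-1-yl)phenol F1. Acylation with acryloyl chloride and Et3N gives 5-methoxy-3-(methoxymethoxy)-2-(prop-2-en-1-yl)phenyl prop-2-enoate F2. Ring-closing metathesis with the second-generation Hoveyda–Grubbs catalyst (toluene, 80 °C) gives 8-methoxy-6-(methoxymethoxy)-1-benzoxepin-2(5H)-one F3. Asymmetric 1,4-addition of isopropenylboronic acid pinacol ester ([Rh(cod)Cl]2, the enantiomer of 2,2'-bis(diphenylphosphino)-1,1'-binaphthyl that gives the 4S product, K3PO4, dioxane/water, 40 °C) then delivers lactone 10.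

**Step 8 (cobalt hydroalkoxylation).** The very electron-rich phenol may be attacked by the N-fluoropyridinium oxidant, and hydrogen-atom transfer to the prenyl alkene may compete. The fallback sets out from 12 and comes back at 13. The MOM group is removed first (HCl, MeOH, rt) to give the symmetric 5-methoxy-2-[(2R)-5-methyl-2-(prop-1-en-2-yl)hex-4-en-1-yl]benzene-1,3-diol F4, in which either OH leads to the same ring. Brief treatment with CF3SO3H (2 mol%) in CH2Cl2 at −20 °C cyclises it to (3R)-7-methoxy-2,2-dimethyl-3-(3-methylbut-2-en-1-yl)-3,4-dihydro-2H-1-benzopyran-5-ol F5; the low temperature is needed so the tertiary cation is trapped before it can lose the C3 proton and erode the stereocentre. Re-protection (NaH, MOMCl, DMF) gives 13.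

**Step 11 (lithiation and acylation).** The hindered 2,6-dioxygenated aryllithium may add slowly or in a 1,4 sense to the unsaturated Weinreb amide. The fallback sets out from 13 and comes back at 19. The same aryllithium 18 is quenched with the small electrophile N-methoxy-N-methylacetamide to give 1-[(3R)-7-methoxy-5-(methoxymethoxy)-2,2-dimethyl-3-(3-methylbut-2-en-1-yl)-3,4-dihydro-2H-1-benzopyran-6-yl]ethan-1-one F6. The enone is then built by Claisen–Schmidt condensation of F6 with aldehyde 15 (KOH, EtOH, rt), which gives 19.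

## Further compounds

F1 | step 5 | 5-methoxy-3-(methoxymethoxy)-2-(prop-2-en-1-yl)phenol | C=CCc1c(O)cc(OC)cc1OCOC
F2 | step 5 | 5-methoxy-3-(methoxymethoxy)-2-(prop-2-en-1-yl)phenyl prop-2-enoate | C=CCc1c(OC(=O)C=C)cc(OC)cc1OCOC
F3 | step 5 | 8-methoxy-6-(methoxymethoxy)-1-benzoxepin-2(5H)-one | COc1cc(OCOC)c2CC=CC(=O)Oc2c1
F4 | step 8 | 5-methoxy-2-[(2R)-5-methyl-2-(prop-1-en-2-yl)hex-4-en-1-yl]benzene-1,3-diol | COc1cc(O)c(C[C@H](C(C)=C)CC=C(C)C)c(O)c1
F5 | step 8 | (3R)-7-methoxy-2,2-dimethyl-3-(3-methylbut-2-en-1-yl)-3,4-dihydro-2H-1-benzopyran-5-ol | COc1cc(O)c2C[C@@H](CC=C(C)C)C(C)(C)Oc2c1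
F6 | step 11 | 1-[(3R)-7-methoxy-5-(methoxymethoxy)-2,2-dimethyl-3-(3-methylbut-2-en-1-yl)-3,4-dihydro-2H-1-benzopyran-6-yl]ethan-1-one | COc1cc2c(c(OCOC)c1C(C)=O)C[C@@H](CC=C(C)C)C(C)(C)O2
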